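**Assumption:** dihydroconiferyl alcohol (1) is taken as a catalogue compound; racemic compounds are drawn without stereodescriptors; in step 1 air is the terminal oxidant, so copper(II) acetate is turned over and counts as unchanged.

## Retrosynthetic overview

1. Target 6 ⇐ racemic α-aryloxy ketone 5 by Ru-catalysed asymmetric hydrogenation with dynamic kinetic resolution, which sets C7 and C8 together.
2. Ketone 5 ⇐ C7–C8 disconnection: the acyl anion of 3,4,5-trimethoxybenzaldehyde (Breslow intermediate) plus aryl vinyl ether 2 as a masked aryloxy-carbenium at C8 (NHC-catalysed Markovnikov hydroacylation).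
3. Vinyl ether 2 ⇐ O-vinylation of dihydroconiferyl alcohol 1.
4. No ring is formed; both benzene rings come from the starting materials.

## Route

**Step 1**
Reactants: 1 dihydroconiferyl alcohol, 3-(4-hydroxy-3-methoxyphenyl)propan-1-ol
Product: 2 3-[4-(ethenyloxy)-3-methoxyphenyl]propan-1-ol
Conditions: (CH2=CHBO)3·pyridine (0.7 equiv), Cu(OAc)2 (1.0 equiv), pyridine (10 equiv), CH2Cl2, air, rt, 24 h
Reagents that add atoms: 2,4,6-trivinylcyclotriboroxane–pyridine complex, C=CB1OB(C=C)OB(C=C)O1.c1ccncc1
Why: Chan–Lam-type copper-mediated oxidative O-vinylation, in which the copper(II) phenoxide transmetallates with the vinylboroxine and C–O reductive elimination gives the aryl vinyl ether; the acidic phenol should couple much faster than the aliphatic primary alcohol at room temperature, and no stereocentre is formed.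

**Step 2**
Reactants: 2 3-[4-(ethenyloxy)-3-methoxyphenyl]propan-1-ol; 3 3,4,5-trimethoxybenzaldehyde (1.5 equiv)
Product: 5 racemic 2-[4-(3-hydroxypropyl)-2-methoxyphenoxy]-1-(3,4,5-trimethoxyphenyl)propan-1-one, via Breslow enaminol 4 (not isolated)
Conditions: 2-(2,6-dimethoxyphenyl)-6,7-dihydro-5H-pyrrolo[2,1-c][1,2,4]triazol-2-ium chloride (20 mol%), K2CO3 (20 mol%), 1,4-dioxane, 110 °C, sealed tube, Ar
Reagents that add atoms: none
Why: Proposed new method: NHC-catalysed intermolecular Markovnikov hydroacylation of an aryl vinyl ether; the triazolylidene adds to 3 to give the nucleophilic Breslow enaminol 4 (acyl anion equivalent), whose O–H proton passes to the terminal CH2 of 2 while its carbon attacks the developing aryloxy-stabilised cation at the O-bearing carbon (concerted, asynchronous ene-type transfer), and collapse of the adduct releases ketone 5 and the carbene; the competing benzoin of 3 is reversible and should drain into the irreversible C–C bond formation; the closest known reactions are the NHC-catalysed intramolecular hydroacylation of enol ethers to benzofuran-3-ones and the intermolecular NHC hydroacylation of styrenes and cyclopropenes; C8 is formed racemic, which is intended.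

**Step 3**
Reactants: 5 racemic 2-[4-(3-hydroxypropyl)-2-methoxyphenoxy]-1-(3,4,5-trimethoxyphenyl)propan-1-one
Product: 6 Surinamensinol A, (1R,2R)-2-[4-(3-hydroxypropyl)-2-methoxyphenoxy]-1-(3,4,5-trimethoxyphenyl)propan-1-ol
Conditions: trans-RuCl2[(R)-XylBINAP][(R)-DAIPEN] (1 mol%), t-BuOK (20 mol%), H2 (10 atm), i-PrOH, 25 °C
Reagents that add atoms: none
Why: Noyori asymmetric hydrogenation with dynamic kinetic resolution: t-BuOK epimerises C8 by reversible deprotonation faster than reduction; the (R),(R)-catalyst delivers hydride to the carbonyl face that gives (S)-1-arylethanols from aryl methyl ketones, which is 7R here because the OAr-bearing carbon outranks the aryl group; the outer-sphere, non-chelated transition state follows the polar Felkin–Anh model (C8–OAr anti to the hydride), which is matched only for the (8R)-ketone, so the product should be the (7R,8R)-threo alcohol.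

## Compound list

1 | dihydroconiferyl alcohol, 3-(4-hydroxy-3-methoxyphenyl)propan-1-ol | COc1cc(CCCO)ccc1O | starting material
2 | 3-[4-(ethenyloxy)-3-methoxyphenyl]propan-1-ol | COc1cc(CCCO)ccc1OC=C | intermediate
3 | 3,4,5-trimethoxybenzaldehyde | COc1cc(C=O)cc(OC)c1OC | starting material
4 | Breslow enaminol, [2-(2,6-dimethoxyphenyl)-6,7-dihydro-5H-pyrrolo[2,1-c][1,2,4]triazol-3-ylidene](3,4,5-trimethoxyphenyl)methanol | OC(=C1N(c2c(OC)cccc2OC)N=C2CCCN12)c1cc(OC)c(OC)c(OC)c1 | intermediate
5 | racemic 2-[4-(3-hydroxypropyl)-2-methoxyphenoxy]-1-(3,4,5-trimethoxyphenyl)propan-1-one | COc1cc(CCCO)ccc1OC(C)C(=O)c1cc(OC)c(OC)c(OC)c1 | intermediate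
6 | Surinamensinol A, (1R,2R)-2-[4-(3-hydroxypropyl)-2-methoxyphenoxy]-1-(3,4,5-trimethoxyphenyl)propan-1-ol | COc1cc(CCCO)ccc1O[C@H](C)[C@H](O)c1cc(OC)c(OC)c(OC)c1 | target

## Step count and risks

Total step count: 3. Longest linear sequence: 3 steps (1 → 2 → 5 → 6).

**Most likely to fail, in order:**

**Step 2 (the intermolecular hydroacylation is unprecedented).** The aryl vinyl ether may be too weakly basic to accept the proton from the Breslow enaminol, leaving only benzoin of 3. The fallback sets out from 3 and comes back at 5; step 1 is then not needed. Aldehyde 3 and acetaldehyde (5 equiv) are joined by a thiazolium-catalysed crossed acyloin condensation (3-benzyl-5-(2-hydroxyethyl)-4-methylthiazolium chloride, Et3N, EtOH, 60 °C), with 3 as the acyl anion donor, to give racemic 2-hydroxy-1-(3,4,5-trimethoxyphenyl)propan-1-one F1. Mesylation (MsCl, Et3N, CH2Cl2, 0 °C) gives racemic 1-oxo-1-(3,4,5-trimethoxyphenyl)propan-2-yl methanesulfonate F2. The phenoxide of 1 (K2CO3, acetone, 50 °C) then displaces the mesylate by SN2 to give 5.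

**Step 3 (diastereoselectivity and rate of epimerisation are untested on this acyclic α-aryloxy ketone).** The fallback sets out from 5 and comes back at 6. Non-chelated Felkin–Anh reduction (NaBH4, 15-crown-5, THF/i-PrOH, −20 °C) gives the racemic threo alcohol, a 1:1 mixture of (1R,2R)- and (1S,2S)-2-[4-(3-hydroxypropyl)-2-methoxyphenoxy]-1-(3,4,5-trimethoxyphenyl)propan-1-ol F3. Resolution by preparative chiral SFC on an amylose carbamate phase then gives 6, at a maximum of 50% yield.

**Step 1 (chemoselectivity for the phenol over the primary alcohol, and moderate Chan–Lam yields).** The fallback sets out from 1 and comes back at 2. Phenol-selective alkylation with 1,2-dibromoethane (5 equiv, K2CO3, acetone, reflux) gives 3-[4-(2-bromoethoxy)-3-methoxyphenyl]propan-1-ol F4. E2 elimination (t-BuOK, 2.5 equiv, DMSO, rt) then gives 2.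

## Further compounds

F1 | step 2 | racemic 2-hydroxy-1-(3,4,5-trimethoxyphenyl)propan-1-one | CC(O)C(=O)c1cc(OC)c(OC)c(OC)c1
F2 | step 2 | racemic 1-oxo-1-(3,4,5-trimethoxyphenyl)propan-2-yl methanesulfonate | CC(OS(C)(=O)=O)C(=O)c1cc(OC)c(OC)c(OC)c1
F3 | step 3 | racemic threo-2-[4-(3-hydroxypropyl)-2-methoxyphenoxy]-1-(3,4,5-trimethoxyphenyl)propan-1-ol, 1:1 (1R,2R) and (1S,2S) | COc1cc(CCCO)ccc1O[C@H](C)[C@H](O)c1cc(OC)c(OC)c(OC)c1.COc1cc(CCCO)ccc1O[C@@H](C)[C@@H](O)c1cc(OC)c(OC)c(OC)c1
F4 | step 1 | 3-[4-(2-bromoethoxy)-3-methoxyphenyl]propan-1-ol | COc1cc(CCCO)ccc1OCCBr
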